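**Retrosynthetic overview**
1. Target 25 ← ring alcohol 18 + angelic acid 23 (late Yamaguchi-type esterification; 23 made from tiglic acid).
2. 18 ← cyclohexenone 17 (Luche reduction sets C-1) ← acyclic dienone 16 by ring-closing metathesis (C-2=C-3), the only ring closure leading to the target ring.
3. 16 ← lactone 13 (vinyl Grignard opening, acetylation) ← lactone 6 (fragment A) + triflate 11 (fragment B) by enolate alkylation (C-5–C-6 bond, sets C-6).
4. 6 ← dimethyl 3-methylglutarate (enzymatic desymmetrisation sets C-7, CBS reduction sets C-9); 11 ← methacrolein (hydrolytic kinetic resolution sets C-4).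
5. Ring order: a temporary δ-lactone (step 3, opened in step 8), then the cyclohexene ring (step 10).

Assumption: the ester C/C=C(/C)C(=O)O is read as (Z)-2-methylbut-2-enoate (angelate); labels used are ring C-1 (angelate), C-3 (methyl), C-4 (OAc), C-6, and side chain C-7 (CHMe), C-8, C-9 (OAc), C-10=C-11, so the target is (1S,4R,6S,7R,9R).

**Fragment A**

Step 1
Reactants: 1 dimethyl 3-methylpentanedioate
Product: 2 (R)-5-methoxy-3-methyl-5-oxopentanoic acid
Conditions: pig liver esterase, pH 7 phosphate buffer/MeOH 4:1, −10 °C, pH-stat with 1 M NaOH; then 2 M HCl to pH 2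
Reagents that add atoms: water, O
Why: Enzymatic desymmetrisation hydrolyses one enantiotopic ester group of the prochiral diester and gives the (R)-half-ester, which fixes C-7.

Step 2
Reactants: 2 (R)-5-methoxy-3-methyl-5-oxopentanoic acid
Product: 4 methyl (R)-3,7-dimethyl-5-oxooct-6-enoate, via acid chloride 3 (not isolated)
Conditions: (COCl)2, DMF (cat.), CH2Cl2, 0 °C → rt, concentrate; then Me2C=CHZnCl (from Me2C=CHMgBr + ZnCl2, THF, 0 °C), Pd(PPh3)4 (3 mol%), THF, 0 °C → rt
Reagents that add atoms: 2-methylprop-1-enylmagnesium bromide, CC(C)=C[Mg]Br; oxalyl chloride, O=C(Cl)C(Cl)=O (gives the Cl of 3 only)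
Why: Negishi acylation couples the acid chloride with the alkenylzinc reagent to the enone without touching the methyl ester or the stereocentre.

Step 3
Reactants: 4 methyl (R)-3,7-dimethyl-5-oxooct-6-enoate
Product: 6 (4R,6R)-4-methyl-6-(2-methylprop-1-en-1-yl)oxan-2-one, via hydroxy ester 5 (not isolated)
Conditions: (S)-Me-CBS oxazaborolidine (0.2 equiv), catecholborane, toluene, −78 °C; MeOH quench; then PPTS (cat.), toluene, 60 °C
Reagents that add atoms: none
Why: Corey–Bakshi–Shibata reduction with the (S)-catalyst treats the alkenyl group as the large substituent and gives the (R)-carbinol (C-9), and lactonisation then gives the cis-4,6-disubstituted δ-lactone.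

**Fragment B**

Step 4
Reactants: 7 2-methylprop-2-enal (methacrolein)
Product: 8 rac-2-(prop-1-en-2-yl)oxirane
Conditions: Me3S+ I−, NaH, DMSO/THF, 0 °C → rt; distil
Reagents that add atoms: trimethylsulfonium iodide, C[S+](C)C.[I-]
Why: Corey–Chaykovsky epoxidation, in which the sulfonium ylide adds 1,2 to the enal and closes to the racemic epoxide.

Step 5
Reactants: 8 rac-2-(prop-1-en-2-yl)oxirane
Product: 9 (S)-3-methylbut-3-ene-1,2-diol
Conditions: (R,R)-Co(salen)(OAc) (trivalent cobalt; salen = N,N′-bis(3,5-di-tert-butylsalicylidene)-1,2-cyclohexanediamine dianion), 0.5 mol%, H2O (0.45 equiv), THF, 0 °C → rt; unreacted epoxide distilled off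
Reagents that add atoms: water, O
Why: Jacobsen hydrolytic kinetic resolution opens only the (S)-epoxide at its CH2 terminus with retention at the stereocentre, giving the (S)-diol that becomes C-4.

Step 6
Reactants: 9 (S)-3-methylbut-3-ene-1,2-diol
Product: 11 (S)-3-methyl-2-(triethylsilyloxy)but-3-en-1-yl trifluoromethanesulfonate, via hydroxy triflate 10 (not isolated)
Conditions: Tf2O (1.05 equiv), 2,6-lutidine (3 equiv), CH2Cl2, −78 °C; then Et3SiOTf (1.2 equiv), −78 → −40 °C; cold silica plug, used at once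
Reagents that add atoms: triflic anhydride, O=S(=O)(OS(=O)(=O)C(F)(F)F)C(F)(F)F; triethylsilyl triflate, CC[Si](CC)(CC)OS(=O)(=O)C(F)(F)F
Why: Chemoselective sulfonylation triflates the primary hydroxyl at −78 °C and the secondary allylic hydroxyl is silylated in the same flask, leaving the stereocentre untouched.

**Fragment union and ring construction**

Step 7
Reactants: 6 (4R,6R)-4-methyl-6-(2-methylprop-1-en-1-yl)oxan-2-one; 11 (S)-3-methyl-2-(triethylsilyloxy)but-3-en-1-yl trifluoromethanesulfonate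
Product: 13 (3S,4R,6R)-4-methyl-3-[(2R)-3-methyl-2-(triethylsilyloxy)but-3-en-1-yl]-6-(2-methylprop-1-en-1-yl)oxan-2-one, via lithium enolate 12 (not isolated)
Conditions: LiN(iPr)2 (1.1 equiv), THF, −78 °C, 45 min; then 11 (1.3 equiv), THF, −78 → −30 °C
Reagents that add atoms: none
Why: SN2 enolate alkylation in which the triflate approaches the half-chair lactone enolate anti to the adjacent C-7 methyl group (1,2-induction), setting C-6 trans to that methyl and joining the two fragments.

Step 8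
Reactants: 13 (3S,4R,6R)-4-methyl-3-[(2R)-3-methyl-2-(triethylsilyloxy)but-3-en-1-yl]-6-(2-methylprop-1-en-1-yl)oxan-2-one
Product: 14 (4S,6R)-4-[(2R,4R)-4-hydroxy-6-methylhept-5-en-2-yl]-7-methyl-6-(triethylsilyloxy)octa-1,7-dien-3-one
Conditions: CH2=CHMgBr (1.3 equiv), THF, −78 °C, 1 h; sat. aq. NH4Cl at −78 °C
Reagents that add atoms: vinylmagnesium bromide, C=C[Mg]Br
Why: Grignard acyl substitution on the lactone stops after one addition because the first adduct does not collapse before the cold quench, so the lactone opens to the vinyl ketone and frees the C-9 hydroxyl.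

Step 9
Reactants: 14 (4S,6R)-4-[(2R,4R)-4-hydroxy-6-methylhept-5-en-2-yl]-7-methyl-6-(triethylsilyloxy)octa-1,7-dien-3-one
Product: 16 (4S,6R)-6-acetoxy-4-[(2R,4R)-4-acetoxy-6-methylhept-5-en-2-yl]-7-methylocta-1,7-dien-3-one, via diol 15 (not isolated)
Conditions: HF·pyridine, pyridine/THF, 0 °C, 2 h; then Ac2O (10 equiv), DMAP (0.2 equiv), 0 °C → rt
Reagents that add atoms: acetic anhydride, CC(=O)OC(C)=O
Why: Fluoride desilylation followed by DMAP-catalysed acetylation in one flask installs both acetates of the target; no stereocentre is involved.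

Step 10
Reactants: 16 (4S,6R)-6-acetoxy-4-[(2R,4R)-4-acetoxy-6-methylhept-5-en-2-yl]-7-methylocta-1,7-dien-3-one
Product: 17 (1R,5S)-5-[(2R,4R)-4-acetoxy-6-methylhept-5-en-2-yl]-2-methyl-4-oxocyclohex-2-en-1-yl acetate
Conditions: second-generation Grubbs catalyst (H2IMes)(PCy3)Cl2Ru=CHPh (5–10 mol%), CH2Cl2 (5 mM), 40 °C, Ar sweep
Reagents that add atoms: none
Why: Ring-closing metathesis joins the vinyl ketone and the isopropenyl group with loss of ethylene to give the six-membered trisubstituted enone, while the hindered C-10=C-11 alkene next to an allylic acetate could only close a seven-membered ring and is left alone.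

Step 11
Reactants: 17 (1R,5S)-5-[(2R,4R)-4-acetoxy-6-methylhept-5-en-2-yl]-2-methyl-4-oxocyclohex-2-en-1-yl acetate
Product: 18 (1R,4S,5S)-5-[(2R,4R)-4-acetoxy-6-methylhept-5-en-2-yl]-4-hydroxy-2-methylcyclohex-2-en-1-yl acetate
Conditions: NaBH4, CeCl3·7H2O, MeOH, −78 °C, 30 min
Reagents that add atoms: none
Why: Luche 1,2-reduction by axial hydride attack on the half-chair enone (C-6 side chain pseudo-equatorial, C-4 acetate pseudo-axial) gives the C-1 alcohol trans to the side chain and cis to the C-4 acetate, i.e. (1S) in target numbering.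

**Angelic acid**

Step 12
Reactants: 19 tiglic acid, (E)-2-methylbut-2-enoic acid
Product: 20 rac-(2R,3S)-2,3-dibromo-2-methylbutanoic acid
Conditions: Br2 (1.05 equiv), CH2Cl2, 0 °C → rt, dark
Reagents that add atoms: bromine, BrBr
Why: Electrophilic anti addition of bromine to the (E)-alkene gives the racemic (2R*,3S*)-dibromide.

Step 13
Reactants: 20 rac-(2R,3S)-2,3-dibromo-2-methylbutanoic acid
Product: 21 (Z)-2-bromobut-2-ene
Conditions: Na2CO3 (1.1 equiv), H2O, 60 °C; product distilled out
Reagents that add atoms: none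
Why: Stereospecific decarboxylative anti elimination of the β-bromo carboxylate (Grob-type fragmentation) converts the (2R*,3S*)-dibromide into the (Z)-bromoalkene.

Step 14
Reactants: 21 (Z)-2-bromobut-2-ene
Product: 23 angelic acid, (Z)-2-methylbut-2-enoic acid, via vinyllithium 22 (not isolated)
Conditions: t-BuLi (2.1 equiv), Et2O, −78 °C, 30 min; CO2 (dry), −78 → 0 °C; cold 1 M HCl
Reagents that add atoms: carbon dioxide, O=C=O
Why: Bromine–lithium exchange and carboxylation both proceed with retention of alkene geometry, so the (Z)-acid is obtained.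

**Final esterification**

Step 15
Reactants: 18 (1R,4S,5S)-5-[(2R,4R)-4-acetoxy-6-methylhept-5-en-2-yl]-4-hydroxy-2-methylcyclohex-2-en-1-yl acetate; 23 angelic acid
Product: 25 (1S,4R,6S)-4-acetoxy-6-[(2R,4R)-4-acetoxy-6-methylhept-5-en-2-yl]-3-methylcyclohex-2-en-1-yl (Z)-2-methylbut-2-enoate, via mixed anhydride 24 (not isolated)
Conditions: 23 (3 equiv), 2,4,6-Cl3C6H2COCl (3 equiv), Et3N (3 equiv), toluene, rt, 2 h; then 18, 75 °C, 24–48 h
Reagents that add atoms: 2,4,6-trichlorobenzoyl chloride, O=C(Cl)c1c(Cl)cc(Cl)cc1Cl (stays in 24 only)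
Why: Yamaguchi-type esterification through the mixed anhydride, run without DMAP, acylates the hindered C-1 alcohol with retention at C-1 and without isomerising the angelate to the tiglate.

**Compound list**
1 | dimethyl 3-methylpentanedioate | COC(=O)CC(C)CC(=O)OC | starting material
2 | (R)-5-methoxy-3-methyl-5-oxopentanoic acid | COC(=O)C[C@H](C)CC(=O)O | intermediate
3 | methyl (S)-5-chloro-3-methyl-5-oxopentanoate | COC(=O)C[C@H](C)CC(=O)Cl | intermediate
4 | methyl (R)-3,7-dimethyl-5-oxooct-6-enoate | COC(=O)C[C@H](C)CC(=O)C=C(C)C | intermediate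
5 | methyl (3R,5R)-5-hydroxy-3,7-dimethyloct-6-enoate | COC(=O)C[C@H](C)C[C@H](C=C(C)C)O | intermediate
6 | (4R,6R)-4-methyl-6-(2-methylprop-1-en-1-yl)oxan-2-one | O=C1C[C@H](C)C[C@H](C=C(C)C)O1 | intermediate
7 | 2-methylprop-2-enal | C=C(C)C=O | starting material
8 | rac-2-(prop-1-en-2-yl)oxirane (racemate) | C=C(C)C1CO1 | intermediate
9 | (S)-3-methylbut-3-ene-1,2-diol | C=C(C)[C@H](O)CO | intermediate
10 | (S)-2-hydroxy-3-methylbut-3-en-1-yl trifluoromethanesulfonate | C=C(C)[C@H](O)COS(=O)(=O)C(F)(F)F | intermediate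
11 | (S)-3-methyl-2-(triethylsilyloxy)but-3-en-1-yl trifluoromethanesulfonate | C=C(C)[C@H](O[Si](CC)(CC)CC)COS(=O)(=O)C(F)(F)F | intermediate
12 | lithium (4R,6R)-4-methyl-6-(2-methylprop-1-en-1-yl)-5,6-dihydro-4H-pyran-2-olate | [Li]OC1=C[C@H](C)C[C@H](C=C(C)C)O1 | intermediate
13 | (3S,4R,6R)-4-methyl-3-[(2R)-3-methyl-2-(triethylsilyloxy)but-3-en-1-yl]-6-(2-methylprop-1-en-1-yl)oxan-2-one | C=C(C)[C@H](O[Si](CC)(CC)CC)C[C@@H]1C(=O)O[C@@H](C=C(C)C)C[C@H]1C | intermediate
14 | (4S,6R)-4-[(2R,4R)-4-hydroxy-6-methylhept-5-en-2-yl]-7-methyl-6-(triethylsilyloxy)octa-1,7-dien-3-one | C=CC(=O)[C@@H](C[C@@H](O[Si](CC)(CC)CC)C(C)=C)[C@H](C)C[C@H](C=C(C)C)O | intermediate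
15 | (4S,6R)-6-hydroxy-4-[(2R,4R)-4-hydroxy-6-methylhept-5-en-2-yl]-7-methylocta-1,7-dien-3-one | C=CC(=O)[C@@H](C[C@@H](O)C(C)=C)[C@H](C)C[C@H](C=C(C)C)O | intermediate
16 | (4S,6R)-6-acetoxy-4-[(2R,4R)-4-acetoxy-6-methylhept-5-en-2-yl]-7-methylocta-1,7-dien-3-one | C=CC(=O)[C@@H](C[C@@H](OC(C)=O)C(C)=C)[C@H](C)C[C@H](C=C(C)C)OC(C)=O | intermediate
17 | (1R,5S)-5-[(2R,4R)-4-acetoxy-6-methylhept-5-en-2-yl]-2-methyl-4-oxocyclohex-2-en-1-yl acetate | O=C1C=C(C)[C@H](OC(C)=O)C[C@H]1[C@H](C)C[C@H](C=C(C)C)OC(C)=O | intermediate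
18 | (1R,4S,5S)-5-[(2R,4R)-4-acetoxy-6-methylhept-5-en-2-yl]-4-hydroxy-2-methylcyclohex-2-en-1-yl acetate | O[C@@H]1C=C(C)[C@H](OC(C)=O)C[C@H]1[C@H](C)C[C@H](C=C(C)C)OC(C)=O | intermediate
19 | tiglic acid, (E)-2-methylbut-2-enoic acid | C/C=C(\C)C(=O)O | starting material
20 | rac-(2R,3S)-2,3-dibromo-2-methylbutanoic acid (racemate, one enantiomer drawn) | C[C@H](Br)[C@](C)(Br)C(=O)O | intermediate
21 | (Z)-2-bromobut-2-ene | C/C=C(/C)Br | intermediate
22 | (E)-but-2-en-2-yllithium (Li in the place of Br, geometry retained) | C/C=C(/C)[Li] | intermediate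
23 | angelic acid, (Z)-2-methylbut-2-enoic acid | C/C=C(/C)C(=O)O | intermediate
24 | (Z)-2-methylbut-2-enoic 2,4,6-trichlorobenzoic anhydride | C/C=C(/C)C(=O)OC(=O)c1c(Cl)cc(Cl)cc1Cl | intermediate
25 | (1S,4R,6S)-4-acetoxy-6-[(2R,4R)-4-acetoxy-6-methylhept-5-en-2-yl]-3-methylcyclohex-2-en-1-yl (Z)-2-methylbut-2-enoate | C/C=C(/C)C(=O)O[C@@H]1C=C(C)[C@H](OC(C)=O)C[C@H]1[C@H](C)C[C@H](C=C(C)C)OC(C)=O | target

**Step count**
Total step count: 15.
Longest linear sequence: 9 steps (1, 2, 3, 7, 8, 9, 10, 11, 15; the sequence 4, 5, 6, 7, 8, 9, 10, 11, 15 is equally long).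

**Steps most likely to fail**

Step 7. C-alkylation of the lactone enolate by a β-silyloxy primary triflate may be slow or diverted to O-alkylation or elimination. The fallback sets out from 6 (through its enolate 12) and alkylates with prenyl bromide (THF, −78 °C), an allylic halide that reacts with the same trans selectivity, to give the prenyl lactone F1. Shi epoxidation (D-fructose-derived ketone, KHSO5, pH 10.5 carbonate buffer, MeCN/dimethoxymethane, 0 °C) then picks the electron-rich prenyl alkene over the C-10=C-11 alkene, which is deactivated by the allylic lactone oxygen, and gives the (R)-epoxide F2. Treatment with Et3SiOTf/2,6-lutidine at −78 °C followed by DBU opens the epoxide at its tertiary carbon and eliminates toward a methyl group, giving the silylated isopropenyl carbinol, which is 13, where the route is rejoined. C-4 is then set by the epoxidation catalyst instead of the kinetic resolution.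

Step 8. The direct Grignard opening may give double or conjugate addition, or enolisation of the hindered lactone. The fallback sets out from 13: aminolysis with Me2AlN(OMe)Me (from AlMe3 and MeNH(OMe)·HCl, CH2Cl2, 0 °C) gives the hydroxy Weinreb amide F3. Immediate silylation (Et3SiOTf, 2,6-lutidine) gives the bis-silyl Weinreb amide F4. CH2=CHMgBr (THF, 0 °C, inverse quench into cold aqueous acid) gives the bis-silyl vinyl ketone F5, over-addition being blocked by the chelated adduct. F5 under the conditions of step 9 gives 16, where the route is rejoined.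

Step 10. Metathesis between an enone and a 1,1-disubstituted alkene is slow; the Ru carbene may load on the C-10=C-11 alkene, and C-6 may epimerise on long heating. The fallback sets out from 16: Luche reduction (NaBH4, CeCl3·7H2O, MeOH, −78 °C) gives the dienol F6 as both C-1 epimers, whose allylic-alcohol vinyl group initiates metathesis readily. Ring-closing metathesis with the same Ru catalyst gives the cyclohexenol F7 as an epimer mixture. MnO2 (CH2Cl2, rt) oxidises both epimers to enone 17, where the route is rejoined before the stereoselective reduction of step 11.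

**Further compounds**
F1 | step 7 | (3S,4R,6R)-4-methyl-3-(3-methylbut-2-en-1-yl)-6-(2-methylprop-1-en-1-yl)oxan-2-one | CC(C)=CC[C@@H]1C(=O)O[C@@H](C=C(C)C)C[C@H]1C
F2 | step 7 | (3S,4R,6R)-3-{[(2R)-3,3-dimethyloxiran-2-yl]methyl}-4-methyl-6-(2-methylprop-1-en-1-yl)oxan-2-one | CC1(C)O[C@@H]1C[C@@H]2C(=O)O[C@@H](C=C(C)C)C[C@H]2C
F3 | step 8 | (2S,4R)-2-[(2R,4R)-4-hydroxy-6-methylhept-5-en-2-yl]-N-methoxy-N,5-dimethyl-4-(triethylsilyloxy)hex-5-enamide | CON(C)C(=O)[C@@H](C[C@@H](O[Si](CC)(CC)CC)C(C)=C)[C@H](C)C[C@H](C=C(C)C)O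
F4 | step 8 | (2S,4R)-N-methoxy-N,5-dimethyl-2-[(2R,4R)-6-methyl-4-(triethylsilyloxy)hept-5-en-2-yl]-4-(triethylsilyloxy)hex-5-enamide | CON(C)C(=O)[C@@H](C[C@@H](O[Si](CC)(CC)CC)C(C)=C)[C@H](C)C[C@H](C=C(C)C)O[Si](CC)(CC)CC
F5 | step 8 | (4S,6R)-7-methyl-4-[(2R,4R)-6-methyl-4-(triethylsilyloxy)hept-5-en-2-yl]-6-(triethylsilyloxy)octa-1,7-dien-3-one | C=CC(=O)[C@@H](C[C@@H](O[Si](CC)(CC)CC)C(C)=C)[C@H](C)C[C@H](C=C(C)C)O[Si](CC)(CC)CC
F6 | step 10 | (4S,6R)-6-acetoxy-4-[(2R,4R)-4-acetoxy-6-methylhept-5-en-2-yl]-7-methylocta-1,7-dien-3-ol, both C-3 epimers | C=CC(O)[C@@H](C[C@@H](OC(C)=O)C(C)=C)[C@H](C)C[C@H](C=C(C)C)OC(C)=O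
F7 | step 10 | (1R,5S)-5-[(2R,4R)-4-acetoxy-6-methylhept-5-en-2-yl]-4-hydroxy-2-methylcyclohex-2-en-1-yl acetate, both C-4 epimers | OC1C=C(C)[C@H](OC(C)=O)C[C@H]1[C@H](C)C[C@H](C=C(C)C)OC(C)=O
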